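Locants: ring atoms carry the target's 1H-indene numbers (C1, C2, C3, C3a, C4 to C7, C7a) in all intermediates, open-chain ones included.
Cuts, from the target backwards: side-chain C=C (Z-selective olefination), C7=C7a (ring-closing metathesis), ring-fusion bond C3a–C7a (5-exo-dig closure of a tertiary C3a radical onto an alkyne), C3a–C4 (γ-addition of a prenyl Grignard reagent to a methyl ketone), C2–C3 (Ireland–Claisen rearrangement of a geranyl ester).
Forward order: open-chain C2/C3 diad, then the oxygenated C3a carbon carrying every ring carbon, then the five-membered ring (key step), then the six-membered ring by metathesis, then the side chain.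
Enabling feature: C3a is a fully substituted carbon wedged between the quaternary carbons C3 and C4 and is therefore reached as a tertiary radical; C7a is sp2 and three atoms (C1, C2, C3) away, so an alkyne hung on C1 takes the radical and leaves the exocyclic methylene from which C7=C7a is made.
Stereochemistry: C2 and C3 (relative and absolute) from the chair transition state of a chiral boron-enolate Ireland–Claisen step; C3a from C2/C3 in the chair-like radical transition state; the Z-alkene from a Still–Gennari olefination.

Key step: step 9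

Assumption: the (R,R)-bromoborane with Et3N in toluene–hexane is taken to give the boron enolate with the propargylic CH2 cis to the allylic oxygen and to lead to the (2S,3S)-acid; should the facial sense be the opposite one, the (S,S)-controller is used.
Remark: 10 to 14 are carried as both epimers at the oxygen-bearing C3a, because this carbon becomes a planar radical in step 9.

Step 1
Reactants: 1 geraniol; 2 5-(trimethylsilyl)pent-4-ynoic acid
Product: 3 (2E)-3,7-dimethylocta-2,6-dien-1-yl 5-(trimethylsilyl)pent-4-ynoate
Conditions: DCC, DMAP (cat.), CH2Cl2, 0 °C → rt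
Reagents that add atoms: none
Why: Steglich esterification of a primary allylic alcohol with an unhindered acid should join the two purchased fragments without touching the silyl alkyne or the alkenes.

Step 2
Reactants: 3 geranyl ester
Product: 5 (2S,3S)-3-ethenyl-3,7-dimethyl-2-[3-(trimethylsilyl)prop-2-yn-1-yl]oct-6-enoic acid, via boron enolate 4 (not isolated)
Conditions: (4R,5R)-2-bromo-1,3-bis{[3,5-bis(trifluoromethyl)phenyl]sulfonyl}-4,5-diphenyl-1,3,2-diazaborolidine [from the (1R,2R)-bis-sulfonamide and BBr3, CH2Cl2], Et3N, toluene–hexane, −78 °C, then −20 → 4 °C; H2O work-up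
Reagents that add atoms: none
Why: In this enantioselective boron-enolate Ireland–Claisen rearrangement the enolate (propargylic CH2 cis to the allylic oxygen) and the E-trisubstituted alkene of the geranyl unit should pass through a chair transition state with the propargyl group and the C3 methyl group both axial, which sets C2 and the quaternary C3 in the required relative sense, while the C2-symmetric bis-sulfonamide ligand on boron selects the enolate face and so the absolute configuration.

Step 3
Reactants: 5 acid
Product: 6 methyl (2S,3S)-3-ethenyl-3,7-dimethyl-2-[3-(trimethylsilyl)prop-2-yn-1-yl]oct-6-enoate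
Conditions: MeI, K2CO3, DMF, rt
Reagents that add atoms: iodomethane, CI
Why: SN2 O-alkylation of the carboxylate should give the methyl ester without epimerisation and masks an acid that would lactonise onto the alkene in step 4 and be oxidised by the photocatalyst in step 9.

Step 4
Reactants: 6 methyl ester
Product: 7 methyl (2S,3R)-3-acetyl-3,7-dimethyl-2-[3-(trimethylsilyl)prop-2-yn-1-yl]oct-6-enoate
Conditions: PdCl2 (10 mol%), CuCl, O2 (1 atm), DMF–H2O, rt
Reagents that add atoms: water, O
Why: Tsuji–Wacker oxidation should convert the monosubstituted vinyl group on the quaternary carbon into the methyl ketone with Markovnikov selectivity, the trisubstituted alkene and the silyl-capped alkyne being too hindered to compete.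

Step 5
Reactants: 7 methyl ketone
Product: 9 methyl (2S,3R)-3-acetyl-6,6-dimethoxy-3-methyl-2-[3-(trimethylsilyl)prop-2-yn-1-yl]hexanoate, via keto aldehyde 8 (not isolated)
Conditions: O3, CH2Cl2–MeOH, −78 °C (indicator end point); Me2S, −78 °C → rt; then p-TsOH (cat.), rt
Reagents that add atoms: methanol, CO
Why: Ozonolysis should cleave the only remaining alkene (the silyl alkyne reacts far more slowly) and acid-catalysed acetalisation in methanol masks the aldehyde, which removes a 5-exo radical trap before the key step and stores the carbonyl needed for the side chain.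

Step 6
Reactants: 9 keto acetal
Product: 11 methyl (2S,3R)-6,6-dimethoxy-3-{2-[(methoxyoxalyl)oxy]-3,3-dimethylpent-4-en-2-yl}-3-methyl-2-[3-(trimethylsilyl)prop-2-yn-1-yl]hexanoate (both C3a epimers), via magnesium alkoxide 10 (not isolated)
Conditions: 3-methylbut-2-enylmagnesium chloride, THF, −78 °C; then ClC(O)CO2Me, −78 → −20 °C
Reagents that add atoms: 3-methylbut-2-en-1-ylmagnesium chloride, CC(C)=CC[Mg]Cl; methyl chlorooxoacetate, COC(=O)C(=O)Cl
Why: γ-Selective (SE2′, six-membered transition state) addition of the prenyl Grignard reagent to the methyl ketone should forge the C3a–C4 bond, and trapping the hindered magnesium alkoxide cold with the reactive oxalyl half-ester chloride gives the radical precursor before retro-allylation or lactonisation onto the C2 ester can set in; the new carbinol centre forms as a mixture, which is immaterial.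

Step 7
Reactants: 11 methyl oxalate
Product: 12 methyl (2S,3R)-6,6-dimethoxy-3-{2-[(methoxyoxalyl)oxy]-3,3-dimethyl-5-(4,4,5,5-tetramethyl-1,3,2-dioxaborolan-2-yl)pentan-2-yl}-3-methyl-2-[3-(trimethylsilyl)prop-2-yn-1-yl]hexanoate
Conditions: HBpin, [Ir(cod)Cl]2 (1.5 mol%), dppe (3 mol%), CH2Cl2, rt
Reagents that add atoms: pinacolborane, CC1(C)OBOC1(C)C
Why: Iridium-catalysed anti-Markovnikov hydroboration of the only alkene (the internal silyl alkyne and the esters are inert) should saturate a vinyl group that would otherwise undergo 1,2-vinyl shift or capture the alkoxycarbonyl radical in step 9, and leaves a stable primary C–B handle.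

Step 8
Reactants: 12 boronate oxalate
Product: 14 cesium half-oxalate of the C3a alcohol with free terminal alkyne, via silyl alkyne cesium oxalate 13 (not isolated)
Conditions: CsOH·H2O (1.0 equiv), THF–H2O, 0 °C → rt; then K2CO3 (0.2 equiv), MeOH, rt; concentrate
Reagents that add atoms: cesium hydroxide, [Cs+].[OH-]
Why: Saponification should occur only at the unhindered methyl ester of the mixed oxalate (the tert-alkyl ester and the C2 ester are shielded), after which catalytic methoxide removes the alkynyl silyl group by protodesilylation without attacking the now anionic oxalate.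

Step 9
Reactants: 14 cesium oxalate
Product: 15 methyl (1S,2R,3S)-2-(3,3-dimethoxypropyl)-2,3-dimethyl-4-methylidene-3-[2-methyl-4-(4,4,5,5-tetramethyl-1,3,2-dioxaborolan-2-yl)butan-2-yl]cyclopentane-1-carboxylate
Conditions: Ir[dF(CF3)ppy]2(dtbbpy)PF6 (2 mol%), 2,4,6-triisopropylbenzenethiol (5 mol%), H2O (10 equiv), DME–DMF, 0.01 M, blue LEDs, 35 °C
Reagents that add atoms: none
Why: Proposed new method: the photoexcited iridium complex oxidises the oxalate carboxylate, loss of two CO2 gives the tertiary radical at C3a, this adds to the proximal alkyne carbon (C7a), and the vinyl radical takes a hydrogen atom from the thiol, whose thiyl radical is reduced by the reduced photocatalyst and reprotonated by water, so the sequence is redox-neutral. The closest known reaction types are the photoredox fragmentation of tert-alkyl cesium oxalates for intermolecular conjugate addition, tin hydride-mediated 5-exo-dig cyclisation of tertiary radicals onto alkynes, and thiol-cocatalysed photoredox hydrodecarboxylation; new is their combination with an unactivated alkyne and hydrogen-atom termination. The cyclopentane ring closes in the 5-exo-dig mode, forming C3a–C7a at a carbon flanked by two quaternary carbons (C3, C4), which an early radical transition state with a long forming bond should tolerate. The new stereocentre C3a is controlled by C2 and C3: in the chair-like transition state the C2 ester and the C3 dimethoxypropyl chain are pseudo-equatorial, the C3 methyl group is pseudo-axial and nearly eclipsed with one substituent of the planar radical, so the small methyl group of the radical should take that site and the bulky tert-alkyl group the staggered one, which places the two methyl groups cis. The step needs ring closure to outrun hydrogen capture by the tertiary radical, secured by high dilution, low thiol loading and the Thorpe–Ingold effect of C3, and it needs chemoselectivity, secured because the alkyne is the only π-acceptor left within reach after steps 5 and 7 and because the C2 carboxyl group is an ester that the photocatalyst cannot oxidise.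

Step 10
Reactants: 15 methylidenecyclopentane boronate
Product: 16 methyl (1S,2R,3S)-2-(3,3-dimethoxypropyl)-2,3-dimethyl-4-methylidene-3-(2-methylhex-5-en-2-yl)cyclopentane-1-carboxylate
Conditions: vinyl bromide (THF solution), Pd(OAc)2 (5 mol%), RuPhos (10 mol%), K3PO4, toluene–H2O, 80 °C (sealed)
Reagents that add atoms: vinyl bromide, C=CBr
Why: B-alkyl Suzuki–Miyaura coupling of the unhindered primary alkylboronate should extend the chain to the but-3-enyl group needed for ring closure, the hindered ester, the acetal and the 1,1-disubstituted alkene being inert to the mild base and to zerovalent palladium.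

Step 11
Reactants: 16 diene
Product: 17 methyl (2S,3R,3aS)-3-(3,3-dimethoxypropyl)-3,3a,4,4-tetramethyl-2,3,3a,4,5,6-hexahydro-1H-indene-2-carboxylate
Conditions: second-generation Hoveyda–Grubbs catalyst (5 mol%), CH2Cl2, 40 °C
Reagents that add atoms: none
Why: Ring-closing metathesis between the terminal alkene (initiation site) and the exocyclic 1,1-disubstituted alkene should close the six-membered ring and fix the trisubstituted C7=C7a double bond unambiguously, loss of ethene driving the reaction.

Step 12
Reactants: 17 bicyclic ester acetal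
Product: 19 (2S,3R,3aS)-3,3a,4,4-tetramethyl-3-(3-oxopropyl)-2,3,3a,4,5,6-hexahydro-1H-indene-2-carboxylic acid, via trimethylstannyl ester 18 (not isolated)
Conditions: Me3SnOH, ClCH2CH2Cl, 80 °C; then 1 M HCl, THF, rt
Reagents that add atoms: trimethyltin hydroxide, C[Sn](C)(C)O; water, O
Why: Trimethyltin hydroxide should cleave the hindered methyl ester by acyl substitution at neutral pH without epimerising C2, and the dilute acid of the work-up frees the acid and hydrolyses the acetal while being too weak to protonate the trisubstituted alkene and trigger lactonisation.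

Step 13
Reactants: 19 aldehyde acid
Product: 20 (2S,3R,3aS)-3-[(3Z)-5-ethoxy-4-methyl-5-oxopent-3-en-1-yl]-3,3a,4,4-tetramethyl-2,3,3a,4,5,6-hexahydro-1H-indene-2-carboxylic acid
Conditions: (CF3CH2O)2P(O)CH(CH3)CO2Et, KN(SiMe3)2 (2.2 equiv), 18-crown-6, THF, −78 °C
Reagents that add atoms: ethyl 2-[bis(2,2,2-trifluoroethoxy)phosphoryl]propanoate, CCOC(=O)C(C)P(=O)(OCC(F)(F)F)OCC(F)(F)F
Why: Still–Gennari olefination (kinetically controlled Horner–Wadsworth–Emmons reaction of the electron-poor phosphonate with a dissociated potassium counter-ion) should give the Z-trisubstituted enoate, the carboxylate formed by the first equivalent of base staying inert.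

Step 14
Reactants: 20 Z-enoate acid
Product: 21 (2S,3R,3aS)-3-[(3Z)-5-hydroxy-4-methylpent-3-en-1-yl]-3,3a,4,4-tetramethyl-2,3,3a,4,5,6-hexahydro-1H-indene-2-carboxylic acid
Conditions: i-Bu2AlH (4 equiv), CH2Cl2, −78 °C; Rochelle salt work-up
Reagents that add atoms: none
Why: 1,2-Reduction of the conjugated ester by diisobutylaluminium hydride should give the allylic alcohol with the alkene geometry retained, the aluminium carboxylate formed from the free acid resisting hydride at −78 °C.

Step 15
Reactants: 21 hydroxy acid
Product: 22 (2S,3R,3aS)-3-[(3Z)-5-(acetyloxy)-4-methylpent-3-en-1-yl]-3,3a,4,4-tetramethyl-2,3,3a,4,5,6-hexahydro-1H-indene-2-carboxylic acid (target)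
Conditions: Ac2O, pyridine, DMAP (cat.), CH2Cl2, 0 °C → rt; then H2O
Reagents that add atoms: acetic anhydride, CC(=O)OC(C)=O
Why: Nucleophile-catalysed O-acetylation should take the primary allylic alcohol, and any mixed anhydride formed at the hindered carboxylic acid is hydrolysed in the aqueous work-up.

Compound list
1 | geraniol, (2E)-3,7-dimethylocta-2,6-dien-1-ol | CC(C)=CCC/C(C)=C/CO | starting material
2 | 5-(trimethylsilyl)pent-4-ynoic acid | C[Si](C)(C)C#CCCC(=O)O | starting material
3 | (2E)-3,7-dimethylocta-2,6-dien-1-yl 5-(trimethylsilyl)pent-4-ynoate | CC(C)=CCC/C(C)=C/COC(=O)CCC#C[Si](C)(C)C | intermediate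
4 | O-boron enolate of 3 carrying the (4R,5R)-1,3-bis{[3,5-bis(trifluoromethyl)phenyl]sulfonyl}-4,5-diphenyl-1,3,2-diazaborolidin-2-yl group, propargylic CH2 cis to the geranyloxy oxygen | CC(C)=CCC/C(C)=C/CO/C(OB1N(S(=O)(=O)c2cc(cc(c2)C(F)(F)F)C(F)(F)F)[C@H](c2ccccc2)[C@@H](c2ccccc2)N1S(=O)(=O)c1cc(cc(c1)C(F)(F)F)C(F)(F)F)=C\CC#C[Si](C)(C)C | intermediate (not isolated)
5 | (2S,3S)-3-ethenyl-3,7-dimethyl-2-[3-(trimethylsilyl)prop-2-yn-1-yl]oct-6-enoic acid | CC(C)=CCC[C@](C=C)(C)[C@@H](C(=O)O)CC#C[Si](C)(C)C | intermediate
6 | methyl (2S,3S)-3-ethenyl-3,7-dimethyl-2-[3-(trimethylsilyl)prop-2-yn-1-yl]oct-6-enoate | CC(C)=CCC[C@](C=C)(C)[C@@H](C(=O)OC)CC#C[Si](C)(C)C | intermediate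
7 | methyl (2S,3R)-3-acetyl-3,7-dimethyl-2-[3-(trimethylsilyl)prop-2-yn-1-yl]oct-6-enoate | CC(C)=CCC[C@](C(C)=O)(C)[C@@H](C(=O)OC)CC#C[Si](C)(C)C | intermediate
8 | methyl (2S,3R)-3-acetyl-3-methyl-6-oxo-2-[3-(trimethylsilyl)prop-2-yn-1-yl]hexanoate | O=CCC[C@](C(C)=O)(C)[C@@H](C(=O)OC)CC#C[Si](C)(C)C | intermediate (not isolated)
9 | methyl (2S,3R)-3-acetyl-6,6-dimethoxy-3-methyl-2-[3-(trimethylsilyl)prop-2-yn-1-yl]hexanoate | COC(OC)CC[C@](C(C)=O)(C)[C@@H](C(=O)OC)CC#C[Si](C)(C)C | intermediate
10 | chloromagnesium alkoxide of methyl (2S,3R)-3-(2-hydroxy-3,3-dimethylpent-4-en-2-yl)-6,6-dimethoxy-3-methyl-2-[3-(trimethylsilyl)prop-2-yn-1-yl]hexanoate, both carbinol epimers | COC(OC)CC[C@](C(C)(O[Mg]Cl)C(C)(C)C=C)(C)[C@@H](C(=O)OC)CC#C[Si](C)(C)C | intermediate (not isolated)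
11 | methyl (2S,3R)-6,6-dimethoxy-3-{2-[(methoxyoxalyl)oxy]-3,3-dimethylpent-4-en-2-yl}-3-methyl-2-[3-(trimethylsilyl)prop-2-yn-1-yl]hexanoate, both epimers at the oxalate carbon | COC(OC)CC[C@](C(C)(OC(=O)C(=O)OC)C(C)(C)C=C)(C)[C@@H](C(=O)OC)CC#C[Si](C)(C)C | intermediate
12 | methyl (2S,3R)-6,6-dimethoxy-3-{2-[(methoxyoxalyl)oxy]-3,3-dimethyl-5-(4,4,5,5-tetramethyl-1,3,2-dioxaborolan-2-yl)pentan-2-yl}-3-methyl-2-[3-(trimethylsilyl)prop-2-yn-1-yl]hexanoate, both epimers | COC(OC)CC[C@](C(C)(OC(=O)C(=O)OC)C(C)(C)CCB1OC(C)(C)C(C)(C)O1)(C)[C@@H](C(=O)OC)CC#C[Si](C)(C)C | intermediate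
13 | cesium half-oxalate of 12 (oxalate CO2Me replaced by CO2Cs), silyl alkyne retained, both epimers | COC(OC)CC[C@](C(C)(OC(=O)C(=O)[O-])C(C)(C)CCB1OC(C)(C)C(C)(C)O1)(C)[C@@H](C(=O)OC)CC#C[Si](C)(C)C.[Cs+] | intermediate (not isolated)
14 | cesium half-oxalate as 13 with the terminal alkyne free (prop-2-yn-1-yl on C2), both epimers | COC(OC)CC[C@](C(C)(OC(=O)C(=O)[O-])C(C)(C)CCB1OC(C)(C)C(C)(C)O1)(C)[C@@H](C(=O)OC)CC#C.[Cs+] | intermediate
15 | methyl (1S,2R,3S)-2-(3,3-dimethoxypropyl)-2,3-dimethyl-4-methylidene-3-[2-methyl-4-(4,4,5,5-tetramethyl-1,3,2-dioxaborolan-2-yl)butan-2-yl]cyclopentane-1-carboxylate | COC(OC)CC[C@]1(C)[C@@H](C(=O)OC)CC(=C)[C@]1(C)C(C)(C)CCB2OC(C)(C)C(C)(C)O2 | intermediate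
16 | methyl (1S,2R,3S)-2-(3,3-dimethoxypropyl)-2,3-dimethyl-4-methylidene-3-(2-methylhex-5-en-2-yl)cyclopentane-1-carboxylate | COC(OC)CC[C@]1(C)[C@@H](C(=O)OC)CC(=C)[C@]1(C)C(C)(C)CCC=C | intermediate
17 | methyl (2S,3R,3aS)-3-(3,3-dimethoxypropyl)-3,3a,4,4-tetramethyl-2,3,3a,4,5,6-hexahydro-1H-indene-2-carboxylate | COC(OC)CC[C@]1(C)[C@@H](C(=O)OC)CC2=CCCC(C)(C)[C@@]21C | intermediate
18 | trimethylstannyl (2S,3R,3aS)-3-(3,3-dimethoxypropyl)-3,3a,4,4-tetramethyl-2,3,3a,4,5,6-hexahydro-1H-indene-2-carboxylate | COC(OC)CC[C@]1(C)[C@@H](C(=O)O[Sn](C)(C)C)CC2=CCCC(C)(C)[C@@]21C | intermediate (not isolated)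
19 | (2S,3R,3aS)-3,3a,4,4-tetramethyl-3-(3-oxopropyl)-2,3,3a,4,5,6-hexahydro-1H-indene-2-carboxylic acid | O=CCC[C@]1(C)[C@@H](C(=O)O)CC2=CCCC(C)(C)[C@@]21C | intermediate
20 | (2S,3R,3aS)-3-[(3Z)-5-ethoxy-4-methyl-5-oxopent-3-en-1-yl]-3,3a,4,4-tetramethyl-2,3,3a,4,5,6-hexahydro-1H-indene-2-carboxylic acid | CCOC(=O)/C(C)=C\CC[C@]1(C)[C@@H](C(=O)O)CC2=CCCC(C)(C)[C@@]21C | intermediate
21 | (2S,3R,3aS)-3-[(3Z)-5-hydroxy-4-methylpent-3-en-1-yl]-3,3a,4,4-tetramethyl-2,3,3a,4,5,6-hexahydro-1H-indene-2-carboxylic acid | OC/C(C)=C\CC[C@]1(C)[C@@H](C(=O)O)CC2=CCCC(C)(C)[C@@]21C | intermediate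
22 | (2S,3R,3aS)-3-[(3Z)-5-(acetyloxy)-4-methylpent-3-en-1-yl]-3,3a,4,4-tetramethyl-2,3,3a,4,5,6-hexahydro-1H-indene-2-carboxylic acid | CC(=O)OC/C(C)=C\CC[C@]1(C)[C@@H](C(=O)O)CC2=CCCC(C)(C)[C@@]21C | target

Total step count: 15. Longest linear sequence: 15 steps (from 1; 2 is used as purchased).

Steps most likely to fail

Step 9 (proposed new method). The tertiary radical may capture a hydrogen atom before it cyclises, thiyl radicals may add to the terminal alkyne, or the facial selectivity at C3a may be low.

Step 6. The Grignard reagent may enolise the hindered methyl ketone, the addition may reverse (retro-allylation), or the magnesium alkoxide may lactonise onto the C2 ester before O-acylation. The fallback sets out from 9 and makes the C3a–C4 bond intramolecularly, with a carboxyl group in place of the oxalate as radical precursor. Enolisation and triflation (KN(SiMe3)2, PhNTf2, THF, −78 °C) give the enol triflate F1. Alkoxycarbonylation with 3-methylbut-2-en-1-ol (Pd(OAc)2, dppf, CO, Et3N, DMF, 60 °C) gives the prenyl acrylate F2. A reductive Ireland–Claisen rearrangement (copper hydride–silane conjugate reduction to the silyl ketene acetal, then [3,3] shift on warming) gives the quaternary acid F3. Hydroboration as in step 7 (extra HBpin for the acid) gives the boronate acid F4, and K2CO3 in MeOH gives the terminal alkyne acid F5. Barton decarboxylation through the thiohydroxamate ester F6 (t-BuSH, visible light, benzene) with 5-exo-dig cyclisation of the same tertiary radical rejoins the route at 15.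

Step 4. Divalent palladium may cyclise across the 1,6-enyne (vinyl group and silyl alkyne) or oxidise the terminal carbon to the aldehyde instead of forming the ketone. The fallback sets out from 6, reverses the order of the two oxidations and avoids palladium. Ozonolysis and acetalisation under the conditions of step 5, stopped at the indicator end point so that the hindered vinyl group survives, give the vinyl acetal F7. Mukaiyama hydration (Co(acac)2, PhSiH3, O2, i-PrOH), a Markovnikov radical hydration that leaves the silyl alkyne alone, gives the secondary alcohol F8. Immediate Dess–Martin oxidation rejoins the route at 9.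

Further compounds
F1 | step 6 | enol triflate of 9: 1-[(trifluoromethanesulfonyl)oxy]ethenyl in place of acetyl | COC(OC)CC[C@](C(=C)OS(=O)(=O)C(F)(F)F)(C)[C@@H](C(=O)OC)CC#C[Si](C)(C)C
F2 | step 6 | prenyl acrylate: 3-methylbut-2-en-1-yl ester of the 2-substituted acrylic acid formed from F1 | COC(OC)CC[C@](C(=C)C(=O)OCC=C(C)C)(C)[C@@H](C(=O)OC)CC#C[Si](C)(C)C
F3 | step 6 | quaternary acid: 2,3,3-trimethylpent-4-enoic acid carrying at its C2 the quaternary carbon C3 of the chain, both C3a epimers | COC(OC)CC[C@](C(C)(C(=O)O)C(C)(C)C=C)(C)[C@@H](C(=O)OC)CC#C[Si](C)(C)C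
F4 | step 6 | boronate acid: F3 with the vinyl group turned into 2-(4,4,5,5-tetramethyl-1,3,2-dioxaborolan-2-yl)ethyl | COC(OC)CC[C@](C(C)(C(=O)O)C(C)(C)CCB1OC(C)(C)C(C)(C)O1)(C)[C@@H](C(=O)OC)CC#C[Si](C)(C)C
F5 | step 6 | terminal alkyne acid: F4 without the trimethylsilyl group | COC(OC)CC[C@](C(C)(C(=O)O)C(C)(C)CCB1OC(C)(C)C(C)(C)O1)(C)[C@@H](C(=O)OC)CC#C
F6 | step 6 | thiohydroxamate (2-thioxopyridin-1(2H)-yl) ester of F5 | COC(OC)CC[C@](C(C)(C(=O)On1ccccc1=S)C(C)(C)CCB1OC(C)(C)C(C)(C)O1)(C)[C@@H](C(=O)OC)CC#C
F7 | step 4 | vinyl acetal: methyl (2S,3S)-3-ethenyl-6,6-dimethoxy-3-methyl-2-[3-(trimethylsilyl)prop-2-yn-1-yl]hexanoate | COC(OC)CC[C@](C=C)(C)[C@@H](C(=O)OC)CC#C[Si](C)(C)C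
F8 | step 4 | secondary alcohol: analogue of 9 with 1-hydroxyethyl in place of acetyl, both carbinol epimers | COC(OC)CC[C@](C(C)O)(C)[C@@H](C(=O)OC)CC#C[Si](C)(C)C
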